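The constants of this flask are hidden, so its clock must be read from the zeta run, the same flask followed up to 20.0 h.

| flask | substrate | partner | remark | time |
|---|---|---|---|---|
| zeta | 0.50 M | 0.80 equiv | the very flask that is asked about, followed so far |  |
| flask | 0.50 M | 0.800 equiv |  | 3.0 d |

- zeta (time / h: target / %, intermediate / %): 2.00: 27.1, 4.0; 5.00: 40.8, 6.9; 10.0: 50.0, 8.0; 15.0: 53.3, 8.2; 20.0: 56.3, 7.7

(standard deviation of a reading: 0.5 percentage points)

- the analysis behind the earlier runs scatters by 0.5 percentage points, standard deviation
- a reading or a percentage of target counts all its forms, free or not
- the concentration of target that is asked is that of its free form alone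

- concentration of target (only what is free in solution) at 3.0 d, in M
- concentration of intermediate at 3.0 d, in M
- concentration of substrate at 3.0 d, in M
- concentration of partner at 3.0 d, in M

Partner, at 0.800 equiv, is the limiting reagent. On the first rung of the ladder, target plus intermediate reach 31.1% of the substrate by 2.00 h.

The next rung is the tail. The sum gains 3.5 percentage points from 10.0 h to 15.0 h, then less, 2.5 points, over the next equal span. Read as one decay, these gains give the reacting partner a lifetime of 14.9 h. Each gain carries about 1 point of scatter, so this is a rough reading. The asked time lies 3.50 such lifetimes past the last reading.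

Summing the shrinking gains adds 6.2 points, so the sum should end near 70.2%. That gives the partner return, the product formed per partner charged: 87.8%.

On the last rung stands intermediate, whose readings of 8.0%, 8.2% and 7.7% barely move beyond the scatter.

My own reckoning is therefore [substrate] about 0.149 M, counting no other loss of substrate; [intermediate] about 0.0385 M, held at its last reading; [target], free and bound forms together, about 0.313 M; and [partner] still to react, bound forms included, about 9.44 × 10⁻⁴ M.

The forecast gives 0.285 M, 0.025 M, 0.15 M and 0.02 M for target, intermediate, substrate and partner, saying “I take about 70% consumed”.

The flask gives [target] 0.314 M, [intermediate] 0.0302 M, [substrate] 0.136 M and [partner] 5.41 × 10⁻⁴ M.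

    substrate + partner → target (k = 0.0109 M⁻¹ min⁻¹)
    intermediate → target (k = 1.21 × 10⁻⁴ min⁻¹)
    partner → decomposed reagent (k = 4.84 × 10⁻⁴ min⁻¹)
    partner + target → over-reaction product (k = 2.70 × 10⁻⁴ M⁻¹ min⁻¹)
    substrate + partner → intermediate (k = 0.00177 M⁻¹ min⁻¹)
    partner + target ⇌ idle adduct, settled at all times (K = 4.50 M⁻¹)
    substrate → side product (k = 2.00 × 10⁻⁵ min⁻¹)

In this flask, half of the turnover of substrate + partner into target was done by 0.0986 d, far sooner than the asked 3.0 d, and at that asked time free partner stood at 0.14% of its charge, less than the 27% left of the substrate. Target and intermediate there came to 86.3% of the partner charged, beside the return of 87.8%.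

A second flask holds 0.480 equiv of partner, with all else as here. The return of 87.8% gives 42.1% of the substrate as target plus intermediate. That flask gives 43.2%, with [substrate] at 0.259 M.

The data were computed for substances that don't exist, noise included.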